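Retrosynthesis: the C13 methylene, the C15 carboxyl (bond C4–C15) and the O8 tigloyl group are removed; the lactone bond O6–C12 is opened and O6 is reconnected to C9, giving a 7-oxabicyclo[2.2.1]heptan-2-one that is cut at C9–C10 and C5–C6 into 3-methoxyfuran 5 and (E)-ynenal 9.
Enabling feature: in ring C5–C10 the lactone carbinol C6 and the CH2 group C9 are 1,4-related and C9 adjoins the oxygenated C8, so the ring is a masked furan/alkene (4+2) adduct. The furan oxygen becomes O6, the methoxy-bearing carbon becomes the C8 ketone, and that ketone later lets SmI2 cut the temporary C9–O bond.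
Forward: carbocycle first (oxygen-bridged cycloaddition), then vinyl at C10 and ethynyl at C5, bridge opening and closure of the γ-lactone ring, reduction and acylation at C8, carbonylation to the C4 acrylic acid, and α-methylenation of the lactone last.
Stereochemistry: C5, C6 and C10 come from the catalyst-controlled endo cycloaddition of the E-dienophile, C7 from exo protonation of the bridged enol ether, C8 from equatorial hydride attack anti to the axial C10 methyl; the tiglate is introduced with its E geometry.
Key step: step 5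
Remark: elemane numbering (C1–C15) is used for the ring atoms of all intermediates; the target is (5R,6R,7R,8R,10S), i.e. H-5α, H-6β, H-7α, 8β-acyloxy, 10β-methyl.

Step 1
Reactants: 1 3,4-dibromofuran
Product: 2 3-bromo-4-methoxyfuran
Conditions: NaOMe (1.1 equiv), CuBr (10 mol%), MeOH/NMP, 100 °C
Reagents that add atoms: sodium methoxide C[O-].[Na+]
Why: Copper-catalysed Ullmann-type C–O coupling replaces one bromine, and the first methoxy group makes the ring more electron-rich so that a second substitution should be slower; no stereocentre is involved.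

Step 2
Reactants: 2 3-bromo-4-methoxyfuran; 3 methyl bromoacetate
Product: 5 methyl 2-(4-methoxyfuran-3-yl)acetate, via zinc enolate 4 (not isolated)
Conditions: 3, Zn dust, TMSCl (cat.), THF, 40 °C; then 2, Pd2(dba)3 (2 mol%), XPhos (8 mol%), THF, 65 °C
Reagents that add atoms: none
Why: Zinc insertion gives the Reformatsky reagent, which should undergo palladium-catalysed Negishi-type coupling (α-arylation of a zinc ester enolate) with the heteroaryl bromide under neutral conditions that spare the acid-labile methoxyfuran.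

Step 3
Reactants: 6 (2E)-3-methylpent-2-en-4-yn-1-ol
Product: 8 (2E)-3-methyl-5-(trimethylsilyl)pent-2-en-4-yn-1-ol, via bis-silyl ether 7 (not isolated)
Conditions: n-BuLi (2.2 equiv), THF, −78 °C; TMSCl (2.3 equiv), −78 °C to rt; then 1 M HCl, rt
Reagents that add atoms: chlorotrimethylsilane C[Si](C)(C)Cl
Why: Double deprotonation (O–H and alkynyl C–H), bis-silylation and selective acid cleavage of the labile O–Si bond cap the alkyne terminus without touching the E double bond.

Step 4
Reactants: 8 (2E)-3-methyl-5-(trimethylsilyl)pent-2-en-4-yn-1-ol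
Product: 9 (2E)-3-methyl-5-(trimethylsilyl)pent-2-en-4-ynal
Conditions: MnO2 (10 equiv), CH2Cl2, rt
Reagents that add atoms: none
Why: MnO2 oxidation of an allylic alcohol stops at the enal and keeps the E geometry (methyl cis to formyl), which later becomes the C5/C10 relationship.

Step 5
Reactants: 5 methyl 2-(4-methoxyfuran-3-yl)acetate; 9 (2E)-3-methyl-5-(trimethylsilyl)pent-2-en-4-ynal
Product: 11 methyl 2-[(1R,2S,4S,5R,6S)-6-formyl-5-methyl-3-oxo-5-[(trimethylsilyl)ethynyl]-7-oxabicyclo[2.2.1]heptan-2-yl]acetate, via cycloadduct 10 (not isolated)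
Conditions: 5 (1.5 equiv), (S)-3,3-diphenyl-1-(2-methylphenyl)tetrahydro-1H,3H-pyrrolo[1,2-c][1,3,2]oxazaborole·HNTf2 (20 mol%), CH2Cl2, −78 °C; then 1 M HCl, THF, −78 to 0 °C
Reagents that add atoms: water O
Why: The oxazaborolidinium ion binds the formyl group of 9, and the electron-rich furan then adds in a concerted but asynchronous (4+2) cycloaddition in which C9 (furan C2, next to the methoxy carbon) leads onto the β-carbon C10 and C6 (furan C5) follows onto the α-carbon C5. The closest known reaction types are the Diels–Alder reaction of 3-alkoxyfurans with enones and enals and the chiral-oxazaborolidinium-catalysed Diels–Alder reaction of furans with enals. The carbocycle C5–C6–C7–C8–C9–C10 closes in one suprafacial event across the 2,5-positions of the furan, which leaves the furan oxygen as a one-atom bridge from C6 to C9 (7-oxabicyclo[2.2.1]heptene 10). C6 and C9 are fixed by the bridge, C5 and C10 relative to each other by the E geometry of 9 and relative to the bridge by the endo rule (formyl and methyl endo, the bulky silylethynyl group exo), the absolute sense by the catalyst, which should shield one face so that the diene adds to the Re,Re face of C5=C10 (the mirror-image catalyst is taken if the facial sense is the opposite), and C7 by protonation of the enol ether from the exo face during the acid quench, the endo face being blocked by the formyl and methyl groups. The step needs para-type regioselectivity, secured by the 3-methoxy group that makes C9 the nucleophilic terminus, and site selectivity for the enal double bond, secured by the silyl cap that blocks the alkyne and its terminal carbon. The cold acid quench converts the enol ether into the C8 ketone in the same flask, so that the adduct no longer contains a diene unit and cannot revert.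

Step 6
Reactants: 11 methyl 2-[(1R,2S,4S,5R,6S)-6-formyl-5-methyl-3-oxo-5-[(trimethylsilyl)ethynyl]-7-oxabicyclo[2.2.1]heptan-2-yl]acetate
Product: 12 methyl 2-[(1R,2S,4S,5R,6S)-5-ethynyl-6-formyl-5-methyl-3-oxo-7-oxabicyclo[2.2.1]heptan-2-yl]acetate
Conditions: AgNO3 (10 mol%), acetone/H2O (10:1), rt
Reagents that add atoms: none
Why: Silver-catalysed protodesilylation of the alkynylsilane runs at neutral pH, so that neither the enolisable formyl group nor the ketone can trigger β-elimination of the oxygen bridge or epimerise C5 and C7.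

Step 7
Reactants: 12 methyl 2-[(1R,2S,4S,5R,6S)-5-ethynyl-6-formyl-5-methyl-3-oxo-7-oxabicyclo[2.2.1]heptan-2-yl]acetate
Product: 13 methyl 2-[(1R,2S,4S,5S,6S)-5-ethenyl-6-formyl-5-methyl-3-oxo-7-oxabicyclo[2.2.1]heptan-2-yl]acetate
Conditions: H2 (1 atm), Pd/CaCO3 poisoned with Pb(OAc)2, quinoline, EtOAc, rt
Reagents that add atoms: none
Why: Lindlar-type semihydrogenation should stop at the vinyl group, and aldehyde, ketone and ester are not reduced; it is placed here because no other C=C bond is yet present.

Step 8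
Reactants: 13 methyl 2-[(1R,2S,4S,5S,6S)-5-ethenyl-6-formyl-5-methyl-3-oxo-7-oxabicyclo[2.2.1]heptan-2-yl]acetate
Product: 14 methyl 2-[(1R,2S,4S,5S,6S)-5-ethenyl-6-ethynyl-5-methyl-3-oxo-7-oxabicyclo[2.2.1]heptan-2-yl]acetate
Conditions: TMSCHN2 (1.2 equiv), LiN(i-Pr)2 (1.2 equiv), THF, −78 °C; then 13, −78 °C to rt
Reagents that add atoms: (trimethylsilyl)diazomethane C[Si](C)(C)C=[N+]=[N-]
Why: Colvin homologation (addition of the lithiated diazo reagent to the formyl group, Peterson elimination, 1,2-hydrogen shift of the alkylidene carbene) should turn CHO into C≡CH at −78 °C, where addition to the aldehyde outruns both attack on the hindered ketone and α-deprotonation, so C5 and C7 keep their configuration.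

Step 9
Reactants: 14 methyl 2-[(1R,2S,4S,5S,6S)-5-ethenyl-6-ethynyl-5-methyl-3-oxo-7-oxabicyclo[2.2.1]heptan-2-yl]acetate
Product: 16 (3aS,6S,7S,7aR)-6-ethenyl-7-ethynyl-6-methylhexahydro-1-benzofuran-2,4-dione, via hydroxy ketone 15 (not isolated)
Conditions: SmI2 (2.5 equiv), MeOH (4 equiv), THF, −78 °C; then PPTS (10 mol%), CH2Cl2, rt
Reagents that add atoms: none
Why: SmI2 reduction of the α-alkoxy ketone (ketyl, loss of the C9–O bond, protonation of the samarium enolate at C9) opens the bridge far faster than the ketyl can add to the alkyne, and the freed C6 hydroxyl then closes the trans-fused γ-lactone onto the trans-disposed ester by acid-catalysed transesterification without touching a stereocentre.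

Step 10
Reactants: 16 (3aS,6S,7S,7aR)-6-ethenyl-7-ethynyl-6-methylhexahydro-1-benzofuran-2,4-dione
Product: 17 (3aR,4R,6S,7S,7aR)-6-ethenyl-7-ethynyl-4-hydroxy-6-methylhexahydro-1-benzofuran-2(3H)-one
Conditions: LiBH(s-Bu)3 (1.2 equiv), THF, −78 °C; AcOH quench at −78 °C
Reagents that add atoms: none
Why: The bulky trialkylborohydride should attack the C8 carbonyl from the equatorial side, away from the syn-axial C10 methyl group, to give the axial 8β-alcohol, and the ketone reacts much faster than the lactone.

Step 11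
Reactants: 17 (3aR,4R,6S,7S,7aR)-6-ethenyl-7-ethynyl-4-hydroxy-6-methylhexahydro-1-benzofuran-2(3H)-one; 18 (2E)-2-methylbut-2-enoyl chloride
Product: 19 (3aR,4R,6S,7S,7aR)-6-ethenyl-7-ethynyl-6-methyl-2-oxooctahydro-1-benzofuran-4-yl (2E)-2-methylbut-2-enoate
Conditions: 18 (3 equiv), Et3N (4 equiv), DMAP (0.2 equiv), CH2Cl2, 0 °C to rt
Reagents that add atoms: none
Why: DMAP-catalysed acylation of the hindered axial alcohol with the acid chloride installs the tiglate, whose E geometry is the stable one, and prompt acylation keeps the lactone from migrating to O8.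

Step 12
Reactants: 19 (3aR,4R,6S,7S,7aR)-6-ethenyl-7-ethynyl-6-methyl-2-oxooctahydro-1-benzofuran-4-yl (2E)-2-methylbut-2-enoate
Product: 20 2-[(3aR,4R,6S,7R,7aR)-6-ethenyl-6-methyl-4-{[(2E)-2-methylbut-2-enoyl]oxy}-2-oxooctahydro-1-benzofuran-7-yl]prop-2-enoic acid
Conditions: Pd(OAc)2 (2 mol%), 2-(diphenylphosphino)pyridine (8 mol%), MsOH (10 mol%), CO (30 bar), H2O (10 equiv), acetone, 50 °C
Reagents that add atoms: carbon monoxide [C-]#[O+]; water O
Why: Palladium-catalysed Markovnikov hydroxycarbonylation of a terminal alkyne with the pyridylphosphine/acid system should place the carboxyl group on the internal carbon and give the 2-substituted acrylic acid, while the vinyl group and the conjugated ester do not react under these conditions.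

Step 13
Reactants: 20 2-[(3aR,4R,6S,7R,7aR)-6-ethenyl-6-methyl-4-{[(2E)-2-methylbut-2-enoyl]oxy}-2-oxooctahydro-1-benzofuran-7-yl]prop-2-enoic acid
Product: 22 2-[(3aR,4R,6S,7R,7aR)-6-ethenyl-6-methyl-3-methylidene-4-{[(2E)-2-methylbut-2-enoyl]oxy}-2-oxooctahydro-1-benzofuran-7-yl]prop-2-enoic acid, via carboxy lactone 21 (not isolated)
Conditions: MeOMgOCO2Me (2 M in DMF, 20 equiv), 125 °C; 1 M HCl, 0 °C; then 37% aq. HCHO, Et2NH, NaOAc, AcOH, rt
Reagents that add atoms: formaldehyde C=O
Why: Chelation-driven α-carboxylation of the γ-lactone with methyl magnesium carbonate followed by decarboxylative Mannich methylenation is the classical route to α-methylene lactones; it needs no strong base, so the tiglate and the acrylic acid (present as its carboxylate) should survive.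

Compound list
1 | 3,4-dibromofuran | Brc1cocc1Br | starting material
2 | 3-bromo-4-methoxyfuran | COc1cocc1Br | intermediate
3 | methyl bromoacetate | COC(=O)CBr | starting material
4 | (2-methoxy-2-oxoethyl)zinc bromide (Reformatsky reagent) | COC(=O)C[Zn]Br | intermediate
5 | methyl 2-(4-methoxyfuran-3-yl)acetate | COC(=O)Cc1cocc1OC | intermediate
6 | (2E)-3-methylpent-2-en-4-yn-1-ol | C#C/C(C)=C/CO | starting material
7 | trimethyl{[(2E)-3-methyl-5-(trimethylsilyl)pent-2-en-4-yn-1-yl]oxy}silane | C[Si](C)(C)C#C/C(C)=C/CO[Si](C)(C)C | intermediate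
8 | (2E)-3-methyl-5-(trimethylsilyl)pent-2-en-4-yn-1-ol | C[Si](C)(C)C#C/C(C)=C/CO | intermediate
9 | (2E)-3-methyl-5-(trimethylsilyl)pent-2-en-4-ynal | C[Si](C)(C)C#C/C(C)=C/C=O | intermediate
10 | methyl 2-[(1R,4S,5R,6S)-6-formyl-3-methoxy-5-methyl-5-[(trimethylsilyl)ethynyl]-7-oxabicyclo[2.2.1]hept-2-en-2-yl]acetate (formyl and methyl endo, silylethynyl exo) | C[Si](C)(C)C#C[C@]1(C)[C@H]2C(OC)=C(CC(=O)OC)[C@H](O2)[C@H]1C=O | intermediate
11 | methyl 2-[(1R,2S,4S,5R,6S)-6-formyl-5-methyl-3-oxo-5-[(trimethylsilyl)ethynyl]-7-oxabicyclo[2.2.1]heptan-2-yl]acetate (acetate arm, methyl and formyl endo) | C[Si](C)(C)C#C[C@]1(C)[C@H]2C(=O)[C@@H](CC(=O)OC)[C@H](O2)[C@H]1C=O | intermediate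
12 | methyl 2-[(1R,2S,4S,5R,6S)-5-ethynyl-6-formyl-5-methyl-3-oxo-7-oxabicyclo[2.2.1]heptan-2-yl]acetate | C#C[C@]1(C)[C@H]2C(=O)[C@@H](CC(=O)OC)[C@H](O2)[C@H]1C=O | intermediate
13 | methyl 2-[(1R,2S,4S,5S,6S)-5-ethenyl-6-formyl-5-methyl-3-oxo-7-oxabicyclo[2.2.1]heptan-2-yl]acetate | C=C[C@]1(C)[C@H]2C(=O)[C@@H](CC(=O)OC)[C@H](O2)[C@H]1C=O | intermediate
14 | methyl 2-[(1R,2S,4S,5S,6S)-5-ethenyl-6-ethynyl-5-methyl-3-oxo-7-oxabicyclo[2.2.1]heptan-2-yl]acetate | C=C[C@]1(C)[C@H]2C(=O)[C@@H](CC(=O)OC)[C@H](O2)[C@H]1C#C | intermediate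
15 | methyl 2-[(1S,2R,3S,4S)-4-ethenyl-3-ethynyl-2-hydroxy-4-methyl-6-oxocyclohexyl]acetate | C=C[C@]1(C)CC(=O)[C@@H](CC(=O)OC)[C@H](O)[C@H]1C#C | intermediate
16 | (3aS,6S,7S,7aR)-6-ethenyl-7-ethynyl-6-methylhexahydro-1-benzofuran-2,4-dione (trans-fused lactone) | C=C[C@]1(C)CC(=O)[C@H]2CC(=O)O[C@@H]2[C@H]1C#C | intermediate
17 | (3aR,4R,6S,7S,7aR)-6-ethenyl-7-ethynyl-4-hydroxy-6-methylhexahydro-1-benzofuran-2(3H)-one (axial 8β-hydroxyl) | C=C[C@]1(C)C[C@@H](O)[C@H]2CC(=O)O[C@@H]2[C@H]1C#C | intermediate
18 | (2E)-2-methylbut-2-enoyl chloride (tigloyl chloride) | ClC(=O)/C(C)=C/C | starting material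
19 | (3aR,4R,6S,7S,7aR)-6-ethenyl-7-ethynyl-6-methyl-2-oxooctahydro-1-benzofuran-4-yl (2E)-2-methylbut-2-enoate | C=C[C@]1(C)C[C@@H](OC(=O)/C(C)=C/C)[C@H]2CC(=O)O[C@@H]2[C@H]1C#C | intermediate
20 | 2-[(3aR,4R,6S,7R,7aR)-6-ethenyl-6-methyl-4-{[(2E)-2-methylbut-2-enoyl]oxy}-2-oxooctahydro-1-benzofuran-7-yl]prop-2-enoic acid | C=C[C@]1(C)C[C@@H](OC(=O)/C(C)=C/C)[C@H]2CC(=O)O[C@@H]2[C@H]1C(=C)C(=O)O | intermediate
21 | (3aR,4R,6S,7R,7aR)-7-(1-carboxyethenyl)-6-ethenyl-6-methyl-4-{[(2E)-2-methylbut-2-enoyl]oxy}-2-oxooctahydro-1-benzofuran-3-carboxylic acid (both C3 epimers) | C=C[C@]1(C)C[C@@H](OC(=O)/C(C)=C/C)[C@H]2C(C(=O)O)C(=O)O[C@@H]2[C@H]1C(=C)C(=O)O | intermediate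
22 | 2-[(3aR,4R,6S,7R,7aR)-6-ethenyl-6-methyl-3-methylidene-4-{[(2E)-2-methylbut-2-enoyl]oxy}-2-oxooctahydro-1-benzofuran-7-yl]prop-2-enoic acid (CNP0256928.1) | C=C[C@]1(C)C[C@@H](OC(=O)/C(C)=C/C)[C@H]2C(=C)C(=O)O[C@@H]2[C@H]1C(=C)C(=O)O | target

Total step count: 13. Longest linear sequence: 11 steps (6 → 22 through steps 3–13, or 1 → 22 through steps 1, 2 and 5–13).

Steps most likely to fail

Step 5 (key cycloaddition). What may go wrong: acid-induced collapse of the cycloadduct to a 2-alkylated furan (Friedel–Crafts-type ring opening), slow bond formation at the fully substituted β-carbon, or poor facial selectivity. Fallback: it sets out from 5 and 9 and returns at 11. The two components are combined without any acid in CH2Cl2 at 12 kbar and room temperature, a known way to force alkoxyfurans onto hindered dienophiles with endo preference. This should give the racemic adduct, i.e. 10 together with the mirror-image cycloadduct F1, and the same cold acid quench should give 11 together with the mirror-image keto aldehyde F2. 11 is then separated from F2 by preparative HPLC on a cellulose-based chiral stationary phase.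

Step 12 (hydroxycarbonylation). What may go wrong: loss of Markovnikov regioselectivity at the hindered alkyne, which would deliver the linear unsaturated acid, or palladium-hydride isomerisation. Fallback: it sets out from 19 and returns at 20. Gold-catalysed Markovnikov hydration (Ph3PAuNTf2, H2O, dioxane, 60 °C) should give the methyl ketone F3. Kinetic enolisation at the methyl group (KN(SiMe3)2, PhNTf2, THF, −78 °C) should give the enol triflate F4. Carbonylation of the triflate (Pd(OAc)2, dppp, CO 1 atm, KOAc, DMF/H2O, 60 °C) should then give 20, with the carboxyl position fixed by the triflate.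

Step 13 (α-methylenation). What may go wrong: thermal or basic degradation at 125 °C, such as cleavage of the tiglate or migration of the lactone. Fallback: it sets out from 19 and returns at 22. Soft enolisation of the lactone (TMSOTf, Et3N, CH2Cl2, 0 °C) should give the ketene silyl acetal F5. Dimethyl(methylidene)ammonium iodide (CH2Cl2, rt) should give the Mannich base F6, MeI the methiodide F7, and NaHCO3 (EtOAc/H2O) the methylene lactone F8. F8 is then carried through the conditions of step 12 to 22.

Further compounds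
F1 | step 5 | mirror image of cycloadduct 10 (second component of the racemate) | C[Si](C)(C)C#C[C@@]1(C)[C@@H]2C(OC)=C(CC(=O)OC)[C@@H](O2)[C@@H]1C=O
F2 | step 5 | mirror image of keto aldehyde 11 | C[Si](C)(C)C#C[C@@]1(C)[C@@H]2C(=O)[C@H](CC(=O)OC)[C@@H](O2)[C@@H]1C=O
F3 | step 12 | methyl ketone: 19 with acetyl in place of ethynyl at C5 | C=C[C@]1(C)C[C@@H](OC(=O)/C(C)=C/C)[C@H]2CC(=O)O[C@@H]2[C@H]1C(C)=O
F4 | step 12 | enol triflate: 19 with 1-(trifluoromethylsulfonyloxy)ethenyl in place of ethynyl at C5 | C=C[C@]1(C)C[C@@H](OC(=O)/C(C)=C/C)[C@H]2CC(=O)O[C@@H]2[C@H]1C(=C)OS(=O)(=O)C(F)(F)F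
F5 | step 13 | ketene trimethylsilyl acetal of lactone 19 | C=C[C@]1(C)C[C@@H](OC(=O)/C(C)=C/C)[C@H]2C=C(O[Si](C)(C)C)O[C@@H]2[C@H]1C#C
F6 | step 13 | Mannich base: 19 with a dimethylaminomethyl group at the lactone α-carbon (both epimers) | C=C[C@]1(C)C[C@@H](OC(=O)/C(C)=C/C)[C@H]2C(CN(C)C)C(=O)O[C@@H]2[C@H]1C#C
F7 | step 13 | methiodide of F6 (trimethylammoniomethyl lactone iodide) | C=C[C@]1(C)C[C@@H](OC(=O)/C(C)=C/C)[C@H]2C(C[N+](C)(C)C)C(=O)O[C@@H]2[C@H]1C#C.[I-]
F8 | step 13 | methylene lactone: 19 with the exocyclic methylene at the lactone α-carbon | C=C[C@]1(C)C[C@@H](OC(=O)/C(C)=C/C)[C@H]2C(=C)C(=O)O[C@@H]2[C@H]1C#C
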